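Amounts of target are what the earlier runs offer, and they start slowly.

| flask | substrate | reagent | temperature | remark | time |
|---|---|---|---|---|---|
| blue | 1.2 M | 0.70 equiv | 16 °C | run made earlier |  |
| red | 1.9 M | 0.70 equiv | 41 °C | run made earlier |  |
| beta | 0.88 M | 0.700 equiv | 20 °C |  | 10 d |
| eta | 0.88 M | 0.700 equiv | 50 °C |  | 10 d |
| gamma | 0.88 M | 0.700 equiv | 35 °C |  | 10 d |
| theta | 0.88 M | 0.700 equiv | 5 °C |  | 10 d |

| run | time / d | target / % |
|---|---|---|
| blue | 0.625 | 0 |
| blue | 1.25 | 0 |
| blue | 2.50 | 0 |
| blue | 4.00 | 0 |
| blue | 8.00 | 0.3 |
| red | 0.208 | 0 |
| red | 0.417 | 0.1 |
| red | 0.833 | 0.6 |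
| red | 1.25 | 1.2 |
| red | 3.00 | 4.9 |

(standard deviation of a reading: 0.3 percentage points)

- percent here means substrate units held: one homo dimer counts as two
- steps under discussion: 2 substrate -> homo dimer; substrate + reagent -> intermediate + by-product; intermediate -> target; target + by-product -> side product

* which flask leads in amount of target, in percent of the substrate charged ("all alike" within 1.5 percentage points) (beta / eta / gamma / theta / all alike)
* how much target is there at the end, in percent of the substrate charged: beta
* how much target is there at the end, in percent of the substrate charged: eta
* how much target is there at the end, in percent of the substrate charged: gamma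
* how much target is there at the end, in percent of the substrate charged: theta

Substrate and reagent make intermediate, and intermediate makes target. So at the start intermediate grows with time and target with its square, and I write the share of target as (t/τ) squared. From the last red reading τ is 13.6 d. I call τ the lag time, the time at which this square law would have turned the whole charge into target, and t/τ the count of turns. At fixed equivalents and fixed temperature τ squared goes inversely with the charged [substrate], so at the new charge the red lag time becomes 19.9 d.

One objection is that the earlier red reading at 1.25 d gives only 11.4 d, so the law may already be bending. I keep the late value, because its reading of 4.9 % is larger than the earlier 1.2 % under the same scatter of 0.3 percentage points; it stands at a count of 0.221. The blue run gives 171 d at the new charge, but its reading is no bigger than the scatter.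

Taking ln τ as straight in temperature between the two runs, I get 33.3 d for gamma, and so 8.99 %. Does the weak blue reading spoil this? With that reading twice as high, gamma moves to 10.6 %, which I can accept. The same line gives 0.683 % for beta and 0.0519 % for theta, the latter resting on the blue reading and lying outside the runs.

For eta the lag time is 9.19 d, so the count is 1.09, and the law would print 119 %. That is absurd, since each turn of the reagent step takes one reagent and the charge is 0.700 equiv. I therefore commit to no number for eta, only to its lead over gamma.

The forecast gives 0.6 % for beta, 26 % for eta, 9 % for gamma and 0.05 % for theta, and of the lead it says “Eta likely leads, uncertainly”.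

The flasks give 0.369 % for beta, 15.5 % for eta, 6.94 % for gamma and 0.00717 % for theta, so eta leads.

    2 substrate → homo dimer (k = 2.00 × 10⁻⁶ L mol⁻¹ s⁻¹, Ea = 95.0 kJ mol⁻¹)
    substrate + reagent → intermediate + by-product (k = 9.40 × 10⁻⁶ L mol⁻¹ s⁻¹, Ea = 71.0 kJ mol⁻¹)
    intermediate → target (k = 2.90 × 10⁻⁶ s⁻¹, Ea = 117 kJ mol⁻¹)
    target + by-product → side product (k = 1.00 × 10⁻⁵ L mol⁻¹ s⁻¹, Ea = 98.0 kJ mol⁻¹)
    (constants at 50 °C)

Eta's target corresponds to a count of 0.394, against my 1.09. In theta at 10.0 d, substrate has a half-life of 110 d by the reagent step, while intermediate has one of 3200 d by the step to target, far longer, and theta holds 6.38 % intermediate beside 0.00717 % target. Built from these two half-lives, theta's lag time is 1200 d, 60.3 times the red lag time at the same charge, and its count squared is 0.00691 %.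

The earlier runs and the new flask were computed on assumed constants, noise included.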